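## The problem

- CNP0307265.1 (31) is a daucane ester: a cyclopentane (ring A, C1–C5) trans-fused through C1–C5 to a cycloheptane (ring B, C1 and C5–C10). C1 carries the angular methyl, C4 the isopropyl carbinol, C6 the ester, C8 the spiro-epoxide (C14 is its CH2), and C9 and C10 the diol. The face of the bicycle that carries H5 is called the upper face below.
- Seven ring stereocentres (C1, C4, C5, C6, C8, C9, C10) must be set. O6, the epoxide oxygen, O9 and O10 all lie on the upper face; the C1 methyl and O4 lie on the lower face.
- The centres can be made to control one another. A C6 stereocentre next to a C1=C5 alkene can set C5, C1 and C4 through allylic strain and chelation. The axial C1 methyl shields the lower face of C10. A C10 oxygen biases C9, and a C9 hydroxyl can deliver the epoxide oxygen to C8.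
- The quaternary C1 next to the tertiary C5, with trans geometry, is the hardest element for stepwise annulation, because methyl and a ring methylene at C1 differ little in size.
- The spiro-epoxide beside the cis-diol is acid-labile at tertiary C8, the isovalerate does not tolerate aluminium hydrides or excess strong base, and the tertiary C4 carbinol can eliminate. The epoxide therefore comes last and the ester is installed only after all organometallic steps.
- The enabling feature is that C4 is bonded to C5 and C5 to C1, so a C4 ketone is γ,δ to a C1=C5 alkene, while C10 is the nucleophilic end of a C9 enol derivative tethered to C5 through C6–C8. The two ring-forming bonds C4–C5 and C1–C10 thus form one electrophile–alkene–nucleophile array, the same two bonds that close a farnesyl chain to the daucane skeleton.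

## Retrosynthesis

**Epoxide (31 to 30).** The two C–O bonds of the spiro-epoxide are cut first, giving triol 30 with a C8=C14 methylene. A sulfur-ylide epoxidation of a C8 ketone was the neighbouring cut, but it would need a carbonyl at C8 and has no handle for the face. The allylic C9 hydroxyl of 30 can deliver oxygen to the upper face under neutral conditions, so the acid-labile group is made in the final step.

**Diol (30 to 25, via 29, 28, 26).** The C9–H bond is cut (reduction of enone 28), then the C10–O bond (oxidation of silyloxy diene 26, made from enone 25). Dihydroxylation of a C9=C10 alkene would set both centres at once, but that alkene cannot be reached regioselectively from a C9 ketone whose kinetic enolate forms at C8. The enone can enolise only toward C10, so the order "methylene first, oxygen second" makes the regiochemistry automatic. The forward steps must put O10 anti to the C1 methyl and then add hydride anti to O10.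

**C14 and the ester (25 to 18, via 21, 19).** The C8=C14 bond is cut to ketone 21 and an iminium one-carbon unit. The ester C–O bond and the benzyl ether lead back to 18. Carrying C14 in the chain would add a stereocentre at C8 that is destroyed later. The benzyl group must go while no alkene is present, so hydrogenolysis and acylation are placed directly after the key step. Kinetic enolisation of 21 has to avoid the neopentyl C10 and the ester.

**Key disconnection (18 to 17).** C4–C5 and C1–C10 are cut together, opening both rings to the acyclic E-enone 17 with one stereocentre (C6). Cutting only one ring bond (for example C6–C7 or C1–C10 alone) leaves a cyclopentane that already holds the quaternary centre, which is the hard part. The double cut removes three stereocentres and both rings. The forward cascade must proceed by anti addition across the alkene and through a chelate between O6 and the C4 carbonyl. The benzyl ether is chosen as a Lewis-basic group that does not ionise easily, and the tert-butyldimethylsilyl enol ether as a nucleophile robust enough to survive SnCl4 at low temperature.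

**C4 ketone (17 to 15 and 16).** The C4–isopropyl bond is cut to Weinreb amide 15 and iPrMgCl (16). A ketal at C4 would need acid for removal, which the enol ether cannot survive. A free C4 ketone would compete in the enolisation that makes the enol ether. The amide is inert to amide bases and releases the ketone on neutral work-up. 15 comes from methyl ketone 14 by kinetic O-silylation, and 14 from dioxolane 13.

**C5–C6 bond and the C6 stereocentre (13 to 6 and 9, via 12, 11, 10).** The benzyl ether is removed to give alcohol 12, and the C5–C6 bond is cut to alkenyl iodide 6 and aldehyde 9. An alkenyllithium or alkenylzinc addition would give 12 in one step but cannot carry the Weinreb amide. A chromium-mediated coupling can, at the price of forming racemic 10, which is oxidised to enone 11 and reduced enantioselectively to 12. The fragments are of similar size and carry no stereocentres.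

**Fragments (6 to 1 and 2; 9 to 7).** The C1–CH3 bond of 6 is cut to pent-4-yn-1-ol (1) and AlMe3 (2): syn-carbometalation fixes the E geometry, and the alcohol 4 is taken to acid 5 and amide 6. Aldehyde 9 comes from ethyl levulinate (7) through ketal ester 8.

## Roads not taken

**Alternative 1:** Enone–alkene photocycloaddition followed by glycol cleavage. The cut is C1–C10 and C5–C6, with the C6–C10 bond of a cyclobutane broken later. 3-Methylcyclopent-2-en-1-one A1, bound to a chiral oxazaborolidine activated by AlBr3, would be irradiated with the bis(trimethylsilyloxy)cyclopentene ketal A2 to give the cis-anti-cis tricycle A3. Desilylation and diol cleavage would open it to the cycloheptanedione A4.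
- Merits: two achiral five-membered rings give the quaternary C1 and ring B in two or three operations, the catalyst sets the absolute configuration, and C6, C8 and C10 arrive oxygenated.
- Weak points: the cycloaddition gives a cis ring fusion, so C5 must be inverted through the C4/C6 1,3-dicarbonyl. Four carbonyl-level carbons (C4, C6, C8, C10) then have to be told apart, and isopropyl addition at C4 of an enolisable β-diketone is unattractive. C9 is still unoxidised. The Lewis-acid-catalysed enantioselective version is best established for cyclohexenones with simple alkenes, not for a cyclopentenone with a tetrasubstituted enediol ether.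
- Comparison: this road reaches the bicyclic core faster and uses a known reaction class, which the chosen cascade does not. Against that, the chosen plan delivers the trans fusion, the C4 carbinol with its isopropyl group and the C6 configuration in the ring-forming step, and leaves a single ketone to process.

**Alternative 2:** Type 2 carbonyl-ene closure of ring B. The cut is C6–C7. Me2AlCl would activate the C6 aldehyde of the cyclopentane aldehyde A5, whose side chain carries the protected C9,C10-diol and an isopropenyl group. The ene reaction would give the 8(14)-methylene hydroazulen-6-ol A6.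
- Merits: the reaction class is well established, and it produces the C6 carbinol and the exocyclic C8=C14 alkene together. Only acylation, deprotection and epoxidation would remain, a shorter endgame than the chosen one.
- Weak points: A5 already contains C1, C4, C5, C9 and C10, including the quaternary centre next to two oxygenated carbons, so the real difficulty is moved into the substrate synthesis. The aldehyde is epimerisable at C5. The C6 configuration depends on a seven-membered ene transition state, which is slower than the six-membered case. The acetonide must be removed with acid before the epoxide is made.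
- Comparison: the key step is better precedented and ends closer to the target. The chosen plan instead creates the ring-fusion centres from a precursor with one stereocentre.

**Alternative 3:** Claisen ring expansion. The cut is C1–C10, formed while a C6–O bond breaks. Heating the 2-methylene-5-cyclopentenyl-tetrahydrofuran A7 would give the hydroazulenone A8 with the C9 ketone, a C5=C6 alkene and a C4 ketal.
- Merits: thermal, reagent-free and well known. Chirality is transferred from C6 to the quaternary C1. The C9 ketone is the same handle used here for C8–C10. Hydroboration of C5=C6 anti to the angular methyl should even set H5 and O6 correctly.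
- Weak points: the C6 oxygen is spent and must be reinstalled. C4, C5 and C6 are set in separate operations (hydroboration, ketal removal, isopropyl addition to a hindered, enolisable cyclopentanone). A7 needs an enantioenriched lactone and a carbonyl methylenation.
- Comparison: this key step is safer than the chosen one and the later C8–C10 chemistry would be the same. The chosen plan sets three stereocentres and both rings at once and carries O6 from the start, but its cascade is untested.

Key step: step 13

Remarks on the chemistry:
- Pent-4-yn-1-ol, AlMe3, ethyl levulinate, iPrMgCl, 3-methylbutanoyl chloride and Eschenmoser's salt are taken as commercial.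
- Bicyclic compounds are named with the daucane numbering defined above; "14-nor" marks compounds that lack C14.
- In all bicyclic compounds the C1 methyl and O4 are on the lower face and H5 and O6 on the upper face.

## Route

Step 1
Reactants: 1 pent-4-yn-1-ol; 2 trimethylaluminium
Product: 4 (E)-5-iodo-4-methylpent-4-en-1-ol, via alkenyldimethylalane 3 (not isolated)
Conditions: Cp2ZrCl2 (0.25 equiv), AlMe3 (3 equiv), CH2Cl2, 0 °C to rt; then I2, THF, −30 to 0 °C; aq. potassium sodium tartrate
Reagents that add atoms: iodine, II
Why: Zirconium-catalysed methylalumination (Negishi carboalumination) adds CH3 and Al syn with Al on the terminal carbon, the hydroxyl being carried as its aluminium alkoxide; iodinolysis with retention gives the E-iodide that fixes the later C1=C5 geometry.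

Step 2
Reactants: 4 (E)-5-iodo-4-methylpent-4-en-1-ol
Product: 5 (E)-5-iodo-4-methylpent-4-enoic acid
Conditions: TEMPO (0.2 equiv), PhI(OAc)2 (2.2 equiv), MeCN/H2O 1:1, rt
Reagents that add atoms: water, O
Why: Oxoammonium-mediated oxidation takes the primary alcohol through the aldehyde hydrate to the acid without touching the alkenyl iodide.

Step 3
Reactants: 5 (E)-5-iodo-4-methylpent-4-enoic acid
Product: 6 (E)-5-iodo-N-methoxy-N,4-dimethylpent-4-enamide
Conditions: 1,1'-carbonyldiimidazole, CH2Cl2, rt; then MeNH(OMe)·HCl, rt
Reagents that add atoms: N,O-dimethylhydroxylamine hydrochloride, CNOC.Cl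
Why: Acyl imidazole formation and aminolysis give the Weinreb amide, a latent C4 isopropyl ketone that tolerates the chromium, borane, hydride-base and amide-base steps that follow.

Step 4
Reactants: 7 ethyl levulinate
Product: 8 ethyl 3-(2-methyl-1,3-dioxolan-2-yl)propanoate
Conditions: ethylene glycol, TsOH (cat.), toluene, reflux, water separator
Reagents that add atoms: ethylene glycol, OCCO
Why: Acid-catalysed ketalisation with azeotropic removal of water masks the future C9 ketone.

Step 5
Reactants: 8 ethyl 3-(2-methyl-1,3-dioxolan-2-yl)propanoate
Product: 9 3-(2-methyl-1,3-dioxolan-2-yl)propanal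
Conditions: iBu2AlH (1.1 equiv), CH2Cl2, −78 °C; aq. potassium sodium tartrate
Reagents that add atoms: none
Why: Half-reduction of the ester stops at the aluminium hemiacetal at −78 °C and gives the aldehyde on work-up; the dioxolane is inert.

Step 6
Reactants: 6 (E)-5-iodo-N-methoxy-N,4-dimethylpent-4-enamide; 9 3-(2-methyl-1,3-dioxolan-2-yl)propanal
Product: 10 rac-(E)-6-hydroxy-N-methoxy-N,4-dimethyl-8-(2-methyl-1,3-dioxolan-2-yl)oct-4-enamide
Conditions: CrCl2 (4 equiv), NiCl2 (2 mol %), DMSO, rt
Reagents that add atoms: none
Why: Nozaki–Hiyama–Kishi coupling: the alkenylchromium species forms from the E-iodide with retention and adds only to the aldehyde, leaving the Weinreb amide and ketal untouched; the carbinol is racemic and is corrected in steps 7 and 8.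

Step 7
Reactants: 10 rac-(E)-6-hydroxy-N-methoxy-N,4-dimethyl-8-(2-methyl-1,3-dioxolan-2-yl)oct-4-enamide
Product: 11 (E)-N-methoxy-N,4-dimethyl-8-(2-methyl-1,3-dioxolan-2-yl)-6-oxooct-4-enamide
Conditions: Dess–Martin periodinane (1.3 equiv), CH2Cl2, 0 °C to rt
Reagents that add atoms: none
Why: Dess–Martin oxidation of the allylic alcohol gives the E-enone under conditions too mild to open the dioxolane.

Step 8
Reactants: 11 (E)-N-methoxy-N,4-dimethyl-8-(2-methyl-1,3-dioxolan-2-yl)-6-oxooct-4-enamide
Product: 12 (S,E)-6-hydroxy-N-methoxy-N,4-dimethyl-8-(2-methyl-1,3-dioxolan-2-yl)oct-4-enamide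
Conditions: (R)-2-methyl-CBS-oxazaborolidine (0.2 equiv), catecholborane (1.8 equiv), toluene, −78 °C
Reagents that add atoms: none
Why: Corey–Bakshi–Shibata reduction: the β,β-disubstituted alkenyl group acts as the large substituent, so the (R)-catalyst should give the (S)-carbinol (C6); catecholborane at −78 °C reduces the enone 1,2 and spares the Weinreb amide.

Step 9
Reactants: 12 (S,E)-6-hydroxy-N-methoxy-N,4-dimethyl-8-(2-methyl-1,3-dioxolan-2-yl)oct-4-enamide
Product: 13 (S,E)-6-(benzyloxy)-N-methoxy-N,4-dimethyl-8-(2-methyl-1,3-dioxolan-2-yl)oct-4-enamide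
Conditions: NaH, BnBr, Bu4NI (cat.), THF/DMF, 0 °C to rt
Reagents that add atoms: benzyl bromide, BrCc1ccccc1
Why: Williamson etherification of the sodium alkoxide installs the benzyl ether, the Lewis-basic and poorly ionising group needed for chelation in step 13.

Step 10
Reactants: 13 (S,E)-6-(benzyloxy)-N-methoxy-N,4-dimethyl-8-(2-methyl-1,3-dioxolan-2-yl)oct-4-enamide
Product: 14 (S,E)-6-(benzyloxy)-N-methoxy-N,4-dimethyl-9-oxodec-4-enamide
Conditions: pyridinium tosylate (cat.), acetone/H2O 9:1, 50 °C
Reagents that add atoms: water, O
Why: Mild acid-catalysed ketal hydrolysis frees the methyl ketone; the allylic benzyl ether and the Weinreb amide survive.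

Step 11
Reactants: 14 (S,E)-6-(benzyloxy)-N-methoxy-N,4-dimethyl-9-oxodec-4-enamide
Product: 15 (S,E)-6-(benzyloxy)-9-[(tert-butyldimethylsilyl)oxy]-N-methoxy-N,4-dimethyldeca-4,9-dienamide
Conditions: LiN(iPr)2 (1.1 equiv), THF, −78 °C; tBuMe2SiOTf, −78 °C; pH 7 buffer
Reagents that add atoms: tert-butyldimethylsilyl triflate, CC(C)(C)[Si](C)(C)OS(=O)(=O)C(F)(F)F
Why: Kinetic deprotonation of the methyl ketone at its methyl group and O-silylation give the terminal silyl enol ether; the amide α-protons are several pK units less acidic and stay untouched with one equivalent of base.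

Step 12
Reactants: 15 (S,E)-6-(benzyloxy)-9-[(tert-butyldimethylsilyl)oxy]-N-methoxy-N,4-dimethyldeca-4,9-dienamide; 16 isopropylmagnesium chloride
Product: 17 (S,E)-8-(benzyloxy)-11-[(tert-butyldimethylsilyl)oxy]-2,6-dimethyldodeca-6,11-dien-3-one
Conditions: iPrMgCl (1.5 equiv), THF, 0 °C; pH 7 phosphate buffer
Reagents that add atoms: none
Why: Weinreb ketone synthesis: the Grignard reagent adds once to a chelated tetrahedral intermediate that collapses to the isopropyl ketone only on neutral work-up, so the C4 ketone is released without acid in the presence of the silyl enol ether.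

Step 13
Reactants: 17 (S,E)-8-(benzyloxy)-11-[(tert-butyldimethylsilyl)oxy]-2,6-dimethyldodeca-6,11-dien-3-one
Product: 18 6-(benzyloxy)-4-hydroxy-14-nor-trans-daucan-9-one
Conditions: SnCl4 (1.2 equiv), 2,6-di-tert-butyl-4-methylpyridine (0.3 equiv), CH2Cl2 (0.005 M), −78 °C; then aq. NaHCO3
Reagents that add atoms: none
Why: Proposed new method: SnCl4 is expected to bind the C4 carbonyl and the C6 benzyloxy oxygen; C5 of the E-alkene then adds to the activated carbonyl to give a tertiary C1 cation, which is captured by C10 of the silyl enol ether before chloride removes the silyl group from the resulting oxocarbenium ion to leave the C9 ketone. The closest known reaction types are the Lewis-acid-initiated cyclisation of γ,δ-unsaturated ketones (first bond) and cation–olefin cyclisations terminated by silyl enol ethers (second bond); their combination in one cascade is untested. Ring A closes 5-exo with respect to the carbonyl and 5-endo with respect to the alkene, and ring B closes 7-endo at the enol ether. C5 and C1 are set by anti addition across the E-alkene, which places H5 trans to the C1 methyl; C4 is set by the chelate, which holds O4 cis to C6. The alkene face is chosen by the C6 stereocentre: allylic 1,3-strain with the C1 methyl keeps H6 in the alkene plane, so the chelated carbonyl reaches C5 from the O6 face and the enol ether chain reaches C1 from the opposite face. The step needs the enol ether capture to outrun a 1,2-hydride shift from C5 and ionisation of the allylic ether; the high nucleophilicity of the enol ether, −78 °C, high dilution and a hindered pyridine that removes adventitious acid are meant to secure this.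

Step 14
Reactants: 18 6-(benzyloxy)-4-hydroxy-14-nor-trans-daucan-9-one
Product: 19 4,6-dihydroxy-14-nor-trans-daucan-9-one
Conditions: H2 (1 atm), Pd/C (10 %), EtOAc, rt
Reagents that add atoms: none
Why: Hydrogenolysis of the benzyl ether over palladium; no alkene is present at this stage and the ketone and tertiary alcohol are inert.

Step 15
Reactants: 19 4,6-dihydroxy-14-nor-trans-daucan-9-one; 20 3-methylbutanoyl chloride
Product: 21 4-hydroxy-9-oxo-14-nor-trans-daucan-6-yl 3-methylbutanoate
Conditions: pyridine, DMAP (cat.), CH2Cl2, 0 °C
Reagents that add atoms: none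
Why: DMAP-catalysed acylation of the secondary C6 hydroxyl; the tertiary C4 hydroxyl, flanked by the isopropyl group and the ring fusion, does not react at 0 °C.

Step 16
Reactants: 21 4-hydroxy-9-oxo-14-nor-trans-daucan-6-yl 3-methylbutanoate; 22 Eschenmoser's salt (N,N-dimethylmethyleneiminium iodide)
Product: 25 4-hydroxy-9-oxo-trans-dauc-8(14)-en-6-yl 3-methylbutanoate, via Mannich base 23 (not isolated), via ammonium iodide 24 (not isolated)
Conditions: LiN(iPr)2 (2.1 equiv), THF, −78 °C; 22, −78 °C to rt; then MeI, rt; then DBU, rt
Reagents that add atoms: none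
Why: α-Methylenation by Mannich reaction: the first equivalent of base is taken by the C4 hydroxyl, and kinetic enolisation then occurs at C8, away from the neopentyl C10 and faster than at the ester. The enolate adds to the iminium salt, and N-methylation followed by E1cB elimination gives the exocyclic enone.

Step 17
Reactants: 25 4-hydroxy-9-oxo-trans-dauc-8(14)-en-6-yl 3-methylbutanoate
Product: 26 4,9-bis(triethylsilyloxy)-trans-dauca-8(14),9-dien-6-yl 3-methylbutanoate
Conditions: Et3SiOTf (2.5 equiv), Et3N (4 equiv), CH2Cl2, −78 to 0 °C
Reagents that add atoms: triethylsilyl triflate, CC[Si](CC)(CC)OS(=O)(=O)C(F)(F)F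
Why: Soft enolisation with silyl triflate and amine: the enone can enolise only toward C10, giving the 2-silyloxy diene, and the tertiary C4 hydroxyl is silylated at the same time; the ester is not enolised under these conditions.

Step 18
Reactants: 26 4,9-bis(triethylsilyloxy)-trans-dauca-8(14),9-dien-6-yl 3-methylbutanoate
Product: 28 9-oxo-4,10-bis(triethylsilyloxy)-trans-dauc-8(14)-en-6-yl 3-methylbutanoate, via silyloxy epoxide 27 (not isolated)
Conditions: mCPBA (1.05 equiv), CH2Cl2, −20 to 0 °C
Reagents that add atoms: 3-chloroperbenzoic acid, OOC(=O)c1cccc(Cl)c1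
Why: Rubottom oxidation: the peracid epoxidises the electron-rich enol ether double bond from the upper face, anti to the axial C1 methyl, and the silyloxy epoxide opens with 1,4-silyl migration to the α'-silyloxy enone, which sets C10.

Step 19
Reactants: 28 9-oxo-4,10-bis(triethylsilyloxy)-trans-dauc-8(14)-en-6-yl 3-methylbutanoate
Product: 29 9-hydroxy-4,10-bis(triethylsilyloxy)-trans-dauc-8(14)-en-6-yl 3-methylbutanoate
Conditions: NaBH4, CeCl3·7H2O, MeOH, −78 °C
Reagents that add atoms: none
Why: Luche reduction gives clean 1,2-reduction; hydride should add axially from the lower face, anti to the axial C10–O bond (Felkin–Anh) and away from the silyl ether, which places the C9 hydroxyl on the upper face cis to O10. The ester is inert to NaBH4 at −78 °C.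

Step 20
Reactants: 29 9-hydroxy-4,10-bis(triethylsilyloxy)-trans-dauc-8(14)-en-6-yl 3-methylbutanoate
Product: 30 4,9,10-trihydroxy-trans-dauc-8(14)-en-6-yl 3-methylbutanoate
Conditions: HF·pyridine, pyridine, THF, 0 °C to rt
Reagents that add atoms: none
Why: Fluoride cleavage of both triethylsilyl ethers under buffered conditions that leave the ester and the allylic alcohol intact; it is done before the epoxide exists.

Step 21
Reactants: 30 4,9,10-trihydroxy-trans-dauc-8(14)-en-6-yl 3-methylbutanoate
Product: 31 8,14-epoxy-4,9,10-trihydroxy-trans-daucan-6-yl 3-methylbutanoate (CNP0307265.1)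
Conditions: VO(acac)2 (5 mol %), tBuOOH (1.5 equiv), CH2Cl2, 0 °C to rt
Reagents that add atoms: tert-butyl hydroperoxide, CC(C)(C)OO
Why: Hydroxyl-directed epoxidation: the vanadium alkoxide of the allylic C9 hydroxyl delivers the peroxide oxygen to the upper face of the 1,1-disubstituted alkene, which sets C8; the neutral conditions spare the spiro-epoxide and the ester.

## Compound list

1 | pent-4-yn-1-ol | C#CCCCO | starting material
2 | trimethylaluminium | C[Al](C)C | starting material
3 | (E)-alkenyldimethylalane of the aluminium alkoxide of 4-methylpent-4-en-1-ol (Al on C5) | C[Al](C)/C=C(\C)CCCO[Al](C)C | intermediate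
4 | (E)-5-iodo-4-methylpent-4-en-1-ol | OCCC/C(C)=C/I | intermediate
5 | (E)-5-iodo-4-methylpent-4-enoic acid | OC(=O)CC/C(C)=C/I | intermediate
6 | (E)-5-iodo-N-methoxy-N,4-dimethylpent-4-enamide | CON(C)C(=O)CC/C(C)=C/I | intermediate
7 | ethyl levulinate | CCOC(=O)CCC(C)=O | starting material
8 | ethyl 3-(2-methyl-1,3-dioxolan-2-yl)propanoate | CCOC(=O)CCC1(C)OCCO1 | intermediate
9 | 3-(2-methyl-1,3-dioxolan-2-yl)propanal | O=CCCC1(C)OCCO1 | intermediate
10 | rac-(E)-6-hydroxy-N-methoxy-N,4-dimethyl-8-(2-methyl-1,3-dioxolan-2-yl)oct-4-enamide | CON(C)C(=O)CC/C(C)=C/C(O)CCC1(C)OCCO1 | intermediate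
11 | (E)-N-methoxy-N,4-dimethyl-8-(2-methyl-1,3-dioxolan-2-yl)-6-oxooct-4-enamide | CON(C)C(=O)CC/C(C)=C/C(=O)CCC1(C)OCCO1 | intermediate
12 | (S,E)-6-hydroxy-N-methoxy-N,4-dimethyl-8-(2-methyl-1,3-dioxolan-2-yl)oct-4-enamide | CON(C)C(=O)CC/C(C)=C/[C@@H](O)CCC1(C)OCCO1 | intermediate
13 | (S,E)-6-(benzyloxy)-N-methoxy-N,4-dimethyl-8-(2-methyl-1,3-dioxolan-2-yl)oct-4-enamide | CON(C)C(=O)CC/C(C)=C/[C@@H](OCc1ccccc1)CCC1(C)OCCO1 | intermediate
14 | (S,E)-6-(benzyloxy)-N-methoxy-N,4-dimethyl-9-oxodec-4-enamide | CON(C)C(=O)CC/C(C)=C/[C@@H](OCc1ccccc1)CCC(C)=O | intermediate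
15 | (S,E)-6-(benzyloxy)-9-[(tert-butyldimethylsilyl)oxy]-N-methoxy-N,4-dimethyldeca-4,9-dienamide | CON(C)C(=O)CC/C(C)=C/[C@@H](OCc1ccccc1)CCC(=C)O[Si](C)(C)C(C)(C)C | intermediate
16 | isopropylmagnesium chloride | CC(C)[Mg]Cl | starting material
17 | (S,E)-8-(benzyloxy)-11-[(tert-butyldimethylsilyl)oxy]-2,6-dimethyldodeca-6,11-dien-3-one | CC(C)C(=O)CC/C(C)=C/[C@@H](OCc1ccccc1)CCC(=C)O[Si](C)(C)C(C)(C)C | intermediate
18 | 6-(benzyloxy)-4-hydroxy-14-nor-trans-daucan-9-one (4-OH and 1-CH3 lower face; H5 and 6-O upper face) | c1ccccc1CO[C@H]1CCC(=O)C[C@@]2(C)CC[C@@](O)(C(C)C)[C@H]12 | intermediate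
19 | 4,6-dihydroxy-14-nor-trans-daucan-9-one | O[C@H]1CCC(=O)C[C@@]2(C)CC[C@@](O)(C(C)C)[C@H]12 | intermediate
20 | 3-methylbutanoyl chloride (isovaleryl chloride) | CC(C)CC(Cl)=O | starting material
21 | 4-hydroxy-9-oxo-14-nor-trans-daucan-6-yl 3-methylbutanoate | CC(C)CC(=O)O[C@H]1CCC(=O)C[C@@]2(C)CC[C@@](O)(C(C)C)[C@H]12 | intermediate
22 | Eschenmoser's salt (N,N-dimethylmethyleneiminium iodide) | C=[N+](C)C.[I-] | starting material
23 | 8-[(dimethylamino)methyl]-4-hydroxy-9-oxo-14-nor-trans-daucan-6-yl 3-methylbutanoate (C8 epimers) | CC(C)CC(=O)O[C@H]1CC(CN(C)C)C(=O)C[C@@]2(C)CC[C@@](O)(C(C)C)[C@H]12 | intermediate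
24 | trimethylammonium iodide of 23 | CC(C)CC(=O)O[C@H]1CC(C[N+](C)(C)C)C(=O)C[C@@]2(C)CC[C@@](O)(C(C)C)[C@H]12.[I-] | intermediate
25 | 4-hydroxy-9-oxo-trans-dauc-8(14)-en-6-yl 3-methylbutanoate | CC(C)CC(=O)O[C@H]1CC(=C)C(=O)C[C@@]2(C)CC[C@@](O)(C(C)C)[C@H]12 | intermediate
26 | 4,9-bis(triethylsilyloxy)-trans-dauca-8(14),9-dien-6-yl 3-methylbutanoate | CC(C)CC(=O)O[C@H]1CC(=C)C(O[Si](CC)(CC)CC)=C[C@@]2(C)CC[C@@](O[Si](CC)(CC)CC)(C(C)C)[C@H]12 | intermediate
27 | 9,10-epoxide of 26 (epoxide oxygen on the upper face) | CC(C)CC(=O)O[C@H]1CC(=C)[C@@]3(O[Si](CC)(CC)CC)O[C@H]3[C@@]2(C)CC[C@@](O[Si](CC)(CC)CC)(C(C)C)[C@H]12 | intermediate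
28 | 9-oxo-4,10-bis(triethylsilyloxy)-trans-dauc-8(14)-en-6-yl 3-methylbutanoate (10-O upper face) | CC(C)CC(=O)O[C@H]1CC(=C)C(=O)[C@@H](O[Si](CC)(CC)CC)[C@@]2(C)CC[C@@](O[Si](CC)(CC)CC)(C(C)C)[C@H]12 | intermediate
29 | 9-hydroxy-4,10-bis(triethylsilyloxy)-trans-dauc-8(14)-en-6-yl 3-methylbutanoate (9-OH upper face) | CC(C)CC(=O)O[C@H]1CC(=C)[C@@H](O)[C@@H](O[Si](CC)(CC)CC)[C@@]2(C)CC[C@@](O[Si](CC)(CC)CC)(C(C)C)[C@H]12 | intermediate
30 | 4,9,10-trihydroxy-trans-dauc-8(14)-en-6-yl 3-methylbutanoate | CC(C)CC(=O)O[C@H]1CC(=C)[C@@H](O)[C@@H](O)[C@@]2(C)CC[C@@](O)(C(C)C)[C@H]12 | intermediate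
31 | 8,14-epoxy-4,9,10-trihydroxy-trans-daucan-6-yl 3-methylbutanoate, CNP0307265.1 (epoxide O, O9, O10, O6 upper face) | CC(C)CC(=O)O[C@H]1C[C@]2(CO2)[C@@H](O)[C@@H](O)[C@@]2(C)CC[C@@](O)(C(C)C)[C@H]12 | target

## Step count and least certain steps

Total step count: 21. Longest linear sequence: 19 steps (steps 1–3 and 6–21); steps 4 and 5 form the side branch.

**Step 13 (key step, proposed new method).**
- What may go wrong: a 1,2-hydride shift from C5 to the C1 cation followed by semipinacol collapse; desilylation of the enol ether or ionisation of the allylic benzyl ether before ring B closes; erosion of the trans fusion if the cation outlives the chelate. All follow from the seven-membered closure being the slow event.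
- Fallback (known reactions, rings closed one at a time): it sets out from 13 and returns at 18.
 - iPrMgCl converts the Weinreb amide into the isopropyl ketone F1, with the C9 dioxolane still in place.
 - Me2AlCl at −78 °C effects a type 2 carbonyl-ene cyclisation to the methylenecyclopentanol F2, under the same chelation and allylic-strain control of C4 and C5. An endocyclic alkene isomer would converge in the next operation.
 - HCl in CH2Cl2 followed by aqueous acid adds HCl in the Markovnikov sense and hydrolyses the ketal, giving the tertiary chloride methyl ketone F3.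
 - LiN(iPr)2 (2.2 equiv) and Me3SiCl at −78 °C give the bis(trimethylsilyl) derivative F4 (terminal enol ether and O4 silyl ether).
 - TiCl4 ionises the tertiary chloride and the enol ether alkylates the cation (Lewis-acid-mediated tert-alkylation of a silyl enol ether); aqueous work-up removes the O4 silyl group and gives 18.
- Cost: four more operations and weaker control of the ring fusion.

**Step 19.**
- What may go wrong: hydride delivery from the upper face (equatorial attack), because the axial C1 methyl shields the lower face 1,3 to C9. This would invert C9 and, through the directed epoxidation, C8 as well.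
- Fallback: it sets out from 28 and returns at 29. The upper-face reduction is accepted, giving the 9-epi alcohol F5 with an axial hydroxyl. Mitsunobu esterification (PPh3, diisopropyl azodicarboxylate, 4-nitrobenzoic acid) inverts C9 to the 4-nitrobenzoate F6. The activated aryl ester is then cleaved selectively with K2CO3 in MeOH at 0 °C. SN2' attack at C14 is the competing pathway to watch.

**Step 16.**
- What may go wrong: competing deprotonation of the isovalerate α-CH2 or of C10, and acyl transfer to the C4 alkoxide, because a strong amide base meets an ester.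
- Fallback: it sets out from 21 and returns at 25. Soft enolisation with Me3SiOTf/Et3N, without strong base, gives the bis(trimethylsilyl) compound F7 (C8=C9 enol ether expected as the less hindered isomer, O4 silylated). A Mukaiyama–Mannich reaction with 22 in CH2Cl2, then methylation, elimination and mild acidic work-up as before, completes the return.

**Step 8.**
- What may go wrong: insufficient discrimination by the oxazaborolidine between the alkenyl group and the unbranched CH2CH2 chain, giving low enantiomeric purity at C6, the centre that controls all later ones.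
- Fallback: it sets out from 6 and 9 and returns at 12, replacing steps 6–8. A catalytic enantioselective Nozaki–Hiyama–Kishi coupling (CrCl2 with a chiral sulfonamide–oxazoline ligand, NiCl2, Mn powder, Me3SiCl) would form the C5–C6 bond and the stereocentre in one operation. No new compound arises (F0).

## Further compounds

F1 | step 13 | (S,E)-8-(benzyloxy)-2,6-dimethyl-10-(2-methyl-1,3-dioxolan-2-yl)dec-6-en-3-one | CC(C)C(=O)CC/C(C)=C/[C@@H](OCc1ccccc1)CCC1(C)OCCO1
F2 | step 13 | 2-[(S)-1-(benzyloxy)-3-(2-methyl-1,3-dioxolan-2-yl)propyl]-3-methylidene-1-(propan-2-yl)cyclopentan-1-ol (hydroxyl cis to the side chain) | C=C1CC[C@@](O)(C(C)C)[C@@H]1[C@@H](OCc1ccccc1)CCC1(C)OCCO1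
F3 | step 13 | 5-(benzyloxy)-5-[2-chloro-5-hydroxy-2-methyl-5-(propan-2-yl)cyclopentyl]pentan-2-one (chloride epimers) | CC1(Cl)CC[C@@](O)(C(C)C)[C@@H]1[C@@H](OCc1ccccc1)CCC(C)=O
F4 | step 13 | bis(trimethylsilyl) derivative of F3 (terminal enol ether and O4 silyl ether) | CC1(Cl)CC[C@@](O[Si](C)(C)C)(C(C)C)[C@@H]1[C@@H](OCc1ccccc1)CCC(=C)O[Si](C)(C)C
F5 | step 19 | 9-epimer of 29 (9-OH lower face) | CC(C)CC(=O)O[C@H]1CC(=C)[C@H](O)[C@@H](O[Si](CC)(CC)CC)[C@@]2(C)CC[C@@](O[Si](CC)(CC)CC)(C(C)C)[C@H]12
F6 | step 19 | 9-O-(4-nitrobenzoate) of 29 | CC(C)CC(=O)O[C@H]1CC(=C)[C@@H](OC(=O)c3ccc(cc3)[N+](=O)[O-])[C@@H](O[Si](CC)(CC)CC)[C@@]2(C)CC[C@@](O[Si](CC)(CC)CC)(C(C)C)[C@H]12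
F7 | step 16 | 4,9-bis(trimethylsilyloxy)-14-nor-trans-dauc-8-en-6-yl 3-methylbutanoate | CC(C)CC(=O)O[C@H]1CC=C(O[Si](C)(C)C)C[C@@]2(C)CC[C@@](O[Si](C)(C)C)(C(C)C)[C@H]12
F0 | step 8 | none | none
A1 | alternative 1 | 3-methylcyclopent-2-en-1-one | CC1=CC(=O)CC1
A2 | alternative 1 | 7,8-bis(trimethylsilyloxy)-1,4-dioxaspiro[4.4]non-7-ene | C[Si](C)(C)OC1=C(O[Si](C)(C)C)CC2(C1)OCCO2
A3 | alternative 1 | cis-anti-cis 5-4-5 tricyclic ketone with C6,C10 bis(silyl ether) and C8 ketal | O=C1CC[C@@]2(C)[C@@H]1[C@]3(O[Si](C)(C)C)CC4(OCCO4)C[C@]23O[Si](C)(C)C
A4 | alternative 1 | cis-fused 4,6,10-trioxo-14-nordaucane 8-ethylene ketal | O=C1CC[C@@]2(C)[C@@H]1C(=O)CC1(OCCO1)CC2=O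
A5 | alternative 2 | cyclopentanecarbaldehyde with 4-triethylsilyloxy, isopropyl, angular methyl and the acetonide-protected 9,10-diol side chain ending in isopropenyl | O=C[C@H]1[C@](O[Si](CC)(CC)CC)(C(C)C)CC[C@]1(C)[C@@H]2OC(C)(C)O[C@@H]2C(C)=C
A6 | alternative 2 | 8(14)-methylene hydroazulen-6-ol with C9,C10 acetonide and 4-triethylsilyl ether | O[C@H]1CC(=C)[C@@H](OC3(C)C)[C@@H](O3)[C@@]2(C)CC[C@@](O[Si](CC)(CC)CC)(C(C)C)[C@H]12
A7 | alternative 3 | (S)-2-methylene-5-(cyclopentenyl)tetrahydrofuran with 2-methyl and 5,5-ethylenedioxy groups on the cyclopentene | C=C1CC[C@H](O1)C2=C(C)CCC23OCCO3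
A8 | alternative 3 | hydroazulenone with C1 quaternary centre, C9 ketone, C5–C6 alkene and C4 ketal | O=C1CCC=C2C3(OCCO3)CC[C@]2(C)C1
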